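**Plan**

1. Retrosynthetic cuts, in order: O–C15 of the dihydrofuran (alkynol cycloisomerisation); the C8 spiro-epoxide; O–C13 of the tetrahydrofuran (epoxide opening by the 9-hydroxyl); C9–C11 (B-alkyl Suzuki coupling) together with O–C9 ([2,3] shift); O–C20 of the lactone (nitrile plus alcohol); finally ring A at C1–C10 and C3–C4.
2. Enabling feature: C10 lies between the C9 ketone and the C20 ester, C4 is α to the C19 formyl group, and the two acidic carbons are 1,3-related through C5 of ring B, so a three-carbon 1,3-dielectrophile can bridge them and close ring A in one pot.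
3. Forward order: ring B from an arene (quinone monoketal), Michael addition (C5), one-pot (3+3) annulation (ring A, C10, C4), 19,20-lactone, C8/C9 functionalisation and side-chain coupling, 9,13-tetrahydrofuran, 8,17-epoxide, spiro dihydrofuran last.
4. Stereochemistry: C5 from an enamine-catalysed Michael addition; C10 and C4 substrate-controlled in the annulation; C9 by a suprafacial [2,3] shift on the α face; C13 from an asymmetric epoxidation, inverted on ring closure; C6 by hydride from the α face; C8 by hydroxyl-directed epoxidation.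

Key step: step 3

Remark: labdane numbering is used (ring A = C1–C5, C10; ring B = C5–C10; side chain C11–C16; C17 on C8; C18 and C19 on C4; C20 on C10), with β the face of C20. The sense of induction in step 2 is assigned by analogy with nitroalkene additions; the enantiomeric catalyst would be used if it proved opposite.

**Route**

Step 1
Reactants: 1 methyl 2-hydroxy-5-methoxybenzoate
Product: 2 methyl 3,3-dimethoxy-6-oxocyclohexa-1,4-diene-1-carboxylate
Conditions: PhI(OAc)2, MeOH, 0 °C
Reagents that add atoms: methanol (CO)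
Why: Hypervalent-iodine oxidative dearomatisation of a para-methoxyphenol in methanol should give the para-quinone monoketal, which masks C6 at the ketone level and leaves C5 as the doubly activated β-carbon of an alkylidene β-keto ester.

Step 2
Reactants: 2 methyl 3,3-dimethoxy-6-oxocyclohexa-1,4-diene-1-carboxylate; 3 propanal
Product: 4 methyl (6S)-5,5-dimethoxy-2-oxo-6-(1-oxopropan-2-yl)cyclohex-3-ene-1-carboxylate
Conditions: (R)-α,α-diphenylprolinol trimethylsilyl ether (20 mol %), PhCO2H (20 mol %), toluene, 0 °C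
Reagents that add atoms: none
Why: Enamine-catalysed Michael addition of propanal to the doubly activated C5, in which the catalyst shields one enamine face and the usual synclinal transition state is expected to set 6S (C5), while the side-chain α-carbon (C4) and C10 stay epimerisable and are inconsequential.

Step 3
Reactants: 4 methyl (6S)-5,5-dimethoxy-2-oxo-6-(1-oxopropan-2-yl)cyclohex-3-ene-1-carboxylate; 5 1-chloro-3-iodopropane
Product: 7 methyl 4β-formyl-6,6-dimethoxy-4α-methyl-9-oxo-trans-decal-7-ene-10β-carboxylate (5α-H; 4S,5S,10R), via chloropropyl keto ester 6 (not isolated)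
Conditions: K2CO3, DMF, 0 °C to rt; then KOt-Bu, NaI (cat.), THF, 0 °C to rt (one pot)
Reagents that add atoms: none
Why: The potassium enolate of the β-keto ester (C9 ketone, C20 ester), the only carbon acid that K2CO3 deprotonates, attacks the iodide end of 5 at C10 on the face anti to the C5 substituent, which puts C1 trans to C4 and so fixes the C10 quaternary centre (ester β) and the trans A/B fusion. KOt-Bu then forms the (E)-enolate of the α-branched aldehyde, which displaces chloride in a 6-exo-tet closure of ring A (C4 to C3) through a chair transition state. Because the enolate carbon C19 carries only hydrogen cis to C5 there is no allylic strain, so the small formyl group should take the developing axial site 1,3 to the C10 ester and the methyl group the equatorial site, giving the 4β-formyl-4α-methyl centre. The closest known reaction types are the (3+3) double-alkylation annulation of 1,3-related carbon acids with 1,3-dihalopropanes and the base-mediated intramolecular α-alkylation of α-branched aldehydes. The step needs C- over O-alkylation at C10 (soft iodide), C10 before C4 (secured by the pKa gap and the staged bases) and no competing ketone enolate, which the substrate secures because C8 is sp2 and C6 is a ketal carbon without hydrogen.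

Step 4
Reactants: 7 methyl 4β-formyl-6,6-dimethoxy-4α-methyl-9-oxo-trans-decal-7-ene-10β-carboxylate
Product: 8 methyl 4β-cyano-6,6-dimethoxy-4α-methyl-9-oxo-trans-decal-7-ene-10β-carboxylate
Conditions: NH3 (aq), I2, THF, rt
Reagents that add atoms: ammonia (N)
Why: Condensation to the aldimine, N-iodination and loss of HI should give the nitrile, which keeps C19 at the carboxyl oxidation level yet is inert to the bases and hydride used next, with no stereocentre touched.

Step 5
Reactants: 8 methyl 4β-cyano-6,6-dimethoxy-4α-methyl-9-oxo-trans-decal-7-ene-10β-carboxylate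
Product: 9 methyl 4β-cyano-6,6-dimethoxy-4α-methyl-9-oxo-trans-decalin-10β-carboxylate
Conditions: H2 (1 atm), Pd/C, EtOAc, rt
Reagents that add atoms: none
Why: Heterogeneous hydrogenation should saturate the disubstituted C7=C8 enone alkene and leave the nitrile, ester and ketal untouched.

Step 6
Reactants: 9 methyl 4β-cyano-6,6-dimethoxy-4α-methyl-9-oxo-trans-decalin-10β-carboxylate
Product: 12 9-hydroxy-6,6-dimethoxy-19,20-lactone (C19 carbonyl, C20 methylene), via diol nitrile 10 (not isolated), via iminolactone 11 (not isolated)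
Conditions: LiBH4, THF–MeOH, 0 to 50 °C; then NaOAc/AcOH buffer (pH 5), THF–H2O, rt
Reagents that add atoms: water (O)
Why: LiBH4 should reduce the ketone and, assisted by the resulting C9 alkoxyborohydride, the neopentyl C20 ester but not the tertiary nitrile, after which the C20 alkoxide, held 1,3-diaxial to the cyano group, adds to it (Pinner-type) and the iminolactone hydrolyses at pH 5 to the 19,20-lactone without loss of the ketal (the C9 carbinol configuration is irrelevant).

Step 7
Reactants: 12 9-hydroxy-6,6-dimethoxy-19,20-lactone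
Product: 13 9-oxo-6,6-dimethoxy-19,20-lactone
Conditions: Dess–Martin periodinane, pyridine, CH2Cl2, rt
Reagents that add atoms: none
Why: Dess–Martin oxidation of the secondary C9 alcohol should regenerate the ketone, the primary alcohol being tied up in the lactone.

Step 8
Reactants: 13 9-oxo-6,6-dimethoxy-19,20-lactone
Product: 16 8(17)-methylidene-9-oxo-6,6-dimethoxy-19,20-lactone, via Mannich base 14 (not isolated), via ammonium iodide 15 (not isolated)
Conditions: LiN(SiMe3)2, THF, −78 °C; (CH2=NMe2)I, −78 °C to rt; then MeI; then aq. NaHCO3, CH2Cl2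
Reagents that add atoms: N,N-dimethylmethyleneiminium iodide (C=[N+](C)C.[I-])
Why: Mannich methylenation at C8, the only enolisable position because C10 is quaternary, followed by quaternisation and elimination should give the exocyclic enone that carries C17.

Step 9
Reactants: 16 8(17)-methylidene-9-oxo-6,6-dimethoxy-19,20-lactone
Product: 18 17-(phenylsulfanyl)-9-(trifluoromethylsulfonyloxy)-8-ene 6,6-dimethoxy-19,20-lactone, via lithium enolate 17 (not isolated)
Conditions: PhSH, n-BuLi, THF, −78 °C; then PhNTf2, −78 to 0 °C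
Reagents that add atoms: thiophenol (Sc1ccccc1); N-phenylbis(trifluoromethanesulfonimide) (FC(F)(F)S(=O)(=O)N(c1ccccc1)S(=O)(=O)C(F)(F)F)
Why: Conjugate addition of lithium benzenethiolate to C17 generates the C8=C9 enolate regiospecifically and the triflimide should trap it on oxygen as the tetrasubstituted enol triflate.

Step 10
Reactants: 19 2-bromoprop-2-en-1-ol; 20 ethynyltri(propan-2-yl)silane
Product: 21 2-methylidene-4-[tri(propan-2-yl)silyl]but-3-yn-1-ol
Conditions: Pd(PPh3)2Cl2 (cat.), CuI (cat.), i-Pr2NH, THF, rt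
Reagents that add atoms: none
Why: Sonogashira coupling of the vinyl bromide with the terminal silylalkyne.

Step 11
Reactants: 21 2-methylidene-4-[tri(propan-2-yl)silyl]but-3-yn-1-ol
Product: 22 (R)-{2-[(triisopropylsilyl)ethynyl]oxiran-2-yl}methanol
Conditions: Ti(Oi-Pr)4 (cat.), D-(−)-diethyl tartrate (cat.), t-BuOOH, 4 Å molecular sieves, CH2Cl2, −20 °C
Reagents that add atoms: tert-butyl hydroperoxide (CC(C)(C)OO)
Why: Katsuki–Sharpless asymmetric epoxidation of the 2-substituted allylic alcohol, in which D-(−)-tartrate delivers oxygen to the face that gives the R epoxy alcohol (the same sense as for (R)-2-methylglycidol) and so sets the future C13.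

Step 12
Reactants: 22 (R)-{2-[(triisopropylsilyl)ethynyl]oxiran-2-yl}methanol
Product: 23 (S)-2-[(triisopropylsilyl)ethynyl]oxirane-2-carbaldehyde
Conditions: Dess–Martin periodinane, pyridine, CH2Cl2, 0 °C
Reagents that add atoms: none
Why: Buffered Dess–Martin oxidation should give the non-enolisable α-epoxy aldehyde without opening the epoxide.

Step 13
Reactants: 23 (S)-2-[(triisopropylsilyl)ethynyl]oxirane-2-carbaldehyde
Product: 24 (S)-2-ethenyl-2-[(triisopropylsilyl)ethynyl]oxirane
Conditions: Ph3PCH3Br, KN(SiMe3)2, THF, −78 to 0 °C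
Reagents that add atoms: methyltriphenylphosphonium bromide (C[P+](c1ccccc1)(c1ccccc1)c1ccccc1.[Br-])
Why: Wittig methylenation turns the formyl group into the vinyl group (future C12 and C11) without touching the quaternary stereocentre.

Step 14
Reactants: 18 17-(phenylsulfanyl)-9-(trifluoromethylsulfonyloxy)-8-ene 6,6-dimethoxy-19,20-lactone; 24 (S)-2-ethenyl-2-[(triisopropylsilyl)ethynyl]oxirane
Product: 26 17-(phenylsulfanyl)-8-ene lactone carrying the C11–C16 chain (13,16-epoxide, 15-silyl-14-yne) on C9, via alkylborane 25 (not isolated)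
Conditions: 24, 9-BBN-H, THF, rt; then 18, Pd(dppf)Cl2 (cat.), K3PO4 (aq), DMF, 50 °C
Reagents that add atoms: none
Why: Anti-Markovnikov hydroboration of the vinyl group (epoxide and silylalkyne are inert to 9-BBN-H) and B-alkyl Suzuki–Miyaura coupling with the enol triflate should form C9–C11.

Step 15
Reactants: 26 17-(phenylsulfanyl)-8-ene lactone carrying the C11–C16 chain on C9
Product: 29 9α-hydroxy-8(17)-ene 6,6-dimethoxy-19,20-lactone with the 13,16-epoxide side chain, via allylic sulfoxide 27 (not isolated), via sulfenate ester 28 (not isolated)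
Conditions: m-CPBA (1.0 equiv), CH2Cl2, −78 °C; then P(OMe)3, MeOH, rt
Reagents that add atoms: 3-chloroperbenzoic acid (OOC(=O)c1cccc(Cl)c1)
Why: Sulfide oxidation and Mislow–Evans [2,3]-sigmatropic shift, with the sulfenate trapped by the phosphite, should deliver oxygen suprafacially to C9 on the α face, away from the β-oriented C20 bridge on the adjacent C10, giving the 9α-ol and moving the alkene to C8=C17.

Step 16
Reactants: 29 9α-hydroxy-8(17)-ene 6,6-dimethoxy-19,20-lactone with the 13,16-epoxide side chain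
Product: 31 9α,13-epoxy-16-hydroxy-6-oxo-8(17)-ene 19,20-lactone (15-silyl-14-yne), via tetrahydrofuran ketal 30 (not isolated)
Conditions: camphorsulfonic acid (cat.), CH2Cl2, 0 °C; then pyridinium p-toluenesulfonate (cat.), acetone–H2O, rt
Reagents that add atoms: water (O)
Why: Acid-catalysed 5-exo opening of the epoxide by the 9α-hydroxyl at the tertiary propargylic C13 with inversion should form the tetrahydrofuran and fix C13 (alkyne syn to C10, CH2OH syn to C8), after which aqueous acid unmasks the C6 ketone.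

Step 17
Reactants: 31 9α,13-epoxy-16-hydroxy-6-oxo-8(17)-ene 19,20-lactone
Product: 32 16-O-tert-butyldimethylsilyl ether of 31
Conditions: t-BuMe2SiCl, imidazole, DMF, rt
Reagents that add atoms: tert-butyldimethylsilyl chloride (CC(C)(C)[Si](C)(C)Cl)
Why: Silylation of the primary C16 alcohol so that it can neither direct nor intercept the later epoxidation.

Step 18
Reactants: 32 16-O-tert-butyldimethylsilyl ether of 31
Product: 33 6β-hydroxy-8(17)-ene 16-silyl ether
Conditions: NaBH4, MeOH, 0 °C
Reagents that add atoms: none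
Why: Hydride should attack C6 from the open α (equatorial) side because the β face is covered by the C19/C20 lactone bridge, giving the axial 6β-alcohol without reducing the lactone.

Step 19
Reactants: 33 6β-hydroxy-8(17)-ene 16-silyl ether
Product: 34 6β-hydroxy-8β,17-epoxide 16-silyl ether
Conditions: VO(acac)2 (cat.), t-BuOOH, CH2Cl2, 0 °C to rt
Reagents that add atoms: tert-butyl hydroperoxide (CC(C)(C)OO)
Why: Vanadium-catalysed epoxidation directed by the homoallylic axial 6β-hydroxyl, which is 1,3-diaxial to the β face of C8, should deliver oxygen to that face and give the 8β,17-epoxide.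

Step 20
Reactants: 34 6β-hydroxy-8β,17-epoxide 16-silyl ether
Product: 35 6β-acetoxy-8β,17-epoxide 16-silyl ether
Conditions: Ac2O, 4-(dimethylamino)pyridine (cat.), pyridine, rt to 40 °C
Reagents that add atoms: acetic anhydride (CC(=O)OC(C)=O)
Why: Nucleophile-catalysed acetylation of the hindered axial alcohol.

Step 21
Reactants: 35 6β-acetoxy-8β,17-epoxide 16-silyl ether
Product: 36 6β-acetoxy-8β,17;9α,13-diepoxy-16-hydroxy-14-yne 19,20-lactone
Conditions: Bu4NF, AcOH, THF, 0 °C to rt
Reagents that add atoms: none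
Why: Fluoride cleaves the primary silyl ether and the alkynylsilane, acetic acid buffering protecting the acetate and the epoxide.

Step 22
Reactants: 36 6β-acetoxy-8β,17;9α,13-diepoxy-16-hydroxy-14-yne 19,20-lactone
Product: 37 CNP0173713.2 (6β-acetoxy-8β,17;9α,13;15,16-triepoxylabd-14-en-19,20-olide)
Conditions: Mo(CO)6 (cat.), Et3N, Et2O, hν (350 nm), rt
Reagents that add atoms: none
Why: Alkynol cycloisomerisation in which the Mo(CO)5(NEt3) fragment turns the terminal alkyne into a vinylidene that the C16 hydroxyl attacks (5-endo overall), giving the 2,3-dihydrofuran under basic conditions that the acid-labile spiro enol ether tolerates.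

**Compound list**

1 | methyl 2-hydroxy-5-methoxybenzoate | COC(=O)c1cc(OC)ccc1O | starting material
2 | methyl 3,3-dimethoxy-6-oxocyclohexa-1,4-diene-1-carboxylate | COC(=O)C1=CC(OC)(OC)C=CC1=O | intermediate
3 | propanal | CCC=O | starting material
4 | methyl (6S)-5,5-dimethoxy-2-oxo-6-(1-oxopropan-2-yl)cyclohex-3-ene-1-carboxylate (C1 and side-chain α-carbon as epimer mixtures) | COC1(OC)C=CC(=O)C(C(=O)OC)[C@@H]1C(C)C=O | intermediate
5 | 1-chloro-3-iodopropane | ClCCCI | starting material
6 | methyl (1R,6S)-1-(3-chloropropyl)-5,5-dimethoxy-2-oxo-6-(1-oxopropan-2-yl)cyclohex-3-ene-1-carboxylate | COC1(OC)C=CC(=O)[C@](CCCCl)(C(=O)OC)[C@@H]1C(C)C=O | intermediate (not isolated)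
7 | methyl 4β-formyl-6,6-dimethoxy-4α-methyl-9-oxo-trans-decal-7-ene-10β-carboxylate (5α-H; 4S,5S,10R) | COC1(OC)C=CC(=O)[C@@]2(C(=O)OC)CCC[C@](C)(C=O)[C@H]12 | intermediate
8 | methyl 4β-cyano-6,6-dimethoxy-4α-methyl-9-oxo-trans-decal-7-ene-10β-carboxylate | COC1(OC)C=CC(=O)[C@@]2(C(=O)OC)CCC[C@](C)(C#N)[C@H]12 | intermediate
9 | methyl 4β-cyano-6,6-dimethoxy-4α-methyl-9-oxo-trans-decalin-10β-carboxylate | COC1(OC)CCC(=O)[C@@]2(C(=O)OC)CCC[C@](C)(C#N)[C@H]12 | intermediate
10 | 4β-cyano-9-hydroxy-10β-(hydroxymethyl)-6,6-dimethoxy-4α-methyl-trans-decalin | COC1(OC)CCC(O)[C@@]2(CO)CCC[C@](C)(C#N)[C@H]12 | intermediate (not isolated)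
11 | 9-hydroxy-6,6-dimethoxy 19,20-iminolactone (cyclic imidate between C19 and O–C20) | COC1(OC)CCC(O)[C@]23CCC[C@](C)(C(=N)OC2)[C@H]13 | intermediate (not isolated)
12 | 9-hydroxy-6,6-dimethoxy-19,20-lactone (4α-methyl, 5α-H; C9 either epimer) | COC1(OC)CCC(O)[C@]23CCC[C@](C)(C(=O)OC2)[C@H]13 | intermediate
13 | 9-oxo-6,6-dimethoxy-19,20-lactone | COC1(OC)CCC(=O)[C@]23CCC[C@](C)(C(=O)OC2)[C@H]13 | intermediate
14 | 8-[(dimethylamino)methyl]-9-oxo-6,6-dimethoxy-19,20-lactone | COC1(OC)CC(CN(C)C)C(=O)[C@]23CCC[C@](C)(C(=O)OC2)[C@H]13 | intermediate (not isolated)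
15 | 8-[(trimethylammonio)methyl]-9-oxo-6,6-dimethoxy-19,20-lactone iodide | COC1(OC)CC(C[N+](C)(C)C)C(=O)[C@]23CCC[C@](C)(C(=O)OC2)[C@H]13.[I-] | intermediate (not isolated)
16 | 8(17)-methylidene-9-oxo-6,6-dimethoxy-19,20-lactone | COC1(OC)CC(=C)C(=O)[C@]23CCC[C@](C)(C(=O)OC2)[C@H]13 | intermediate
17 | lithium 8-en-9-olate of the 17-(phenylsulfanyl) lactone | COC1(OC)CC(CSc4ccccc4)=C([O-])[C@]23CCC[C@](C)(C(=O)OC2)[C@H]13.[Li+] | intermediate (not isolated)
18 | 17-(phenylsulfanyl)-9-(trifluoromethylsulfonyloxy)-8-ene 6,6-dimethoxy-19,20-lactone | COC1(OC)CC(CSc4ccccc4)=C(OS(=O)(=O)C(F)(F)F)[C@]23CCC[C@](C)(C(=O)OC2)[C@H]13 | intermediate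
19 | 2-bromoprop-2-en-1-ol | OCC(Br)=C | starting material
20 | ethynyltri(propan-2-yl)silane | C#C[Si](C(C)C)(C(C)C)C(C)C | starting material
21 | 2-methylidene-4-[tri(propan-2-yl)silyl]but-3-yn-1-ol | OCC(=C)C#C[Si](C(C)C)(C(C)C)C(C)C | intermediate
22 | (R)-{2-[(triisopropylsilyl)ethynyl]oxiran-2-yl}methanol | OC[C@@]1(CO1)C#C[Si](C(C)C)(C(C)C)C(C)C | intermediate
23 | (S)-2-[(triisopropylsilyl)ethynyl]oxirane-2-carbaldehyde | O=C[C@@]1(CO1)C#C[Si](C(C)C)(C(C)C)C(C)C | intermediate
24 | (S)-2-ethenyl-2-[(triisopropylsilyl)ethynyl]oxirane | C=C[C@@]1(CO1)C#C[Si](C(C)C)(C(C)C)C(C)C | intermediate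
25 | 9-{2-[(S)-2-[(triisopropylsilyl)ethynyl]oxiran-2-yl]ethyl}-9-borabicyclo[3.3.1]nonane | C(C[C@@]1(CO1)C#C[Si](C(C)C)(C(C)C)C(C)C)B2C3CCCC2CCC3 | intermediate (not isolated)
26 | 17-(phenylsulfanyl)-8-ene 6,6-dimethoxy-19,20-lactone with the C11–C16 chain on C9 (13,16-epoxide, 15-silyl-14-yne) | COC1(OC)CC(CSc4ccccc4)=C(CC[C@@]5(CO5)C#C[Si](C(C)C)(C(C)C)C(C)C)[C@]23CCC[C@](C)(C(=O)OC2)[C@H]13 | intermediate
27 | 17-(phenylsulfinyl) analogue of 26 | COC1(OC)CC(CS(=O)c4ccccc4)=C(CC[C@@]5(CO5)C#C[Si](C(C)C)(C(C)C)C(C)C)[C@]23CCC[C@](C)(C(=O)OC2)[C@H]13 | intermediate (not isolated)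
28 | 9α-(phenylsulfanyloxy)-8(17)-ene sulfenate ester | COC1(OC)CC(=C)[C@](OSc4ccccc4)(CC[C@@]5(CO5)C#C[Si](C(C)C)(C(C)C)C(C)C)[C@]23CCC[C@](C)(C(=O)OC2)[C@H]13 | intermediate (not isolated)
29 | 9α-hydroxy-8(17)-ene 6,6-dimethoxy-19,20-lactone with the 13,16-epoxide side chain | COC1(OC)CC(=C)[C@](O)(CC[C@@]5(CO5)C#C[Si](C(C)C)(C(C)C)C(C)C)[C@]23CCC[C@](C)(C(=O)OC2)[C@H]13 | intermediate
30 | 9α,13-epoxy-16-hydroxy-6,6-dimethoxy-8(17)-ene 19,20-lactone (15-silyl-14-yne) | COC1(OC)CC(=C)[C@]4(CC[C@](CO)(C#C[Si](C(C)C)(C(C)C)C(C)C)O4)[C@]23CCC[C@](C)(C(=O)OC2)[C@H]13 | intermediate (not isolated)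
31 | 9α,13-epoxy-16-hydroxy-6-oxo-8(17)-ene 19,20-lactone (15-silyl-14-yne) | O=C1CC(=C)[C@]4(CC[C@](CO)(C#C[Si](C(C)C)(C(C)C)C(C)C)O4)[C@]23CCC[C@](C)(C(=O)OC2)[C@H]13 | intermediate
32 | 16-O-tert-butyldimethylsilyl ether of 31 | O=C1CC(=C)[C@]4(CC[C@](CO[Si](C)(C)C(C)(C)C)(C#C[Si](C(C)C)(C(C)C)C(C)C)O4)[C@]23CCC[C@](C)(C(=O)OC2)[C@H]13 | intermediate
33 | 6β-hydroxy-8(17)-ene 16-silyl ether | O[C@@H]1CC(=C)[C@]4(CC[C@](CO[Si](C)(C)C(C)(C)C)(C#C[Si](C(C)C)(C(C)C)C(C)C)O4)[C@]23CCC[C@](C)(C(=O)OC2)[C@H]13 | intermediate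
34 | 6β-hydroxy-8β,17-epoxide 16-silyl ether | O[C@@H]1C[C@@]5(CO5)[C@]4(CC[C@](CO[Si](C)(C)C(C)(C)C)(C#C[Si](C(C)C)(C(C)C)C(C)C)O4)[C@]23CCC[C@](C)(C(=O)OC2)[C@H]13 | intermediate
35 | 6β-acetoxy-8β,17-epoxide 16-silyl ether | CC(=O)O[C@@H]1C[C@@]5(CO5)[C@]4(CC[C@](CO[Si](C)(C)C(C)(C)C)(C#C[Si](C(C)C)(C(C)C)C(C)C)O4)[C@]23CCC[C@](C)(C(=O)OC2)[C@H]13 | intermediate
36 | 6β-acetoxy-8β,17;9α,13-diepoxy-16-hydroxy-14-yne 19,20-lactone | CC(=O)O[C@@H]1C[C@@]5(CO5)[C@]4(CC[C@](CO)(C#C)O4)[C@]23CCC[C@](C)(C(=O)OC2)[C@H]13 | intermediate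
37 | CNP0173713.2 | CC(=O)O[C@@H]1C[C@@]2(CO2)[C@]2(CC[C@]3(C=COC3)O2)[C@]23CCC[C@](C)(C(=O)OC2)[C@H]13 | target

**Step count and risks**

Total step count: 22. Longest linear sequence: 18 steps (steps 1–9 and 14–22); steps 10–13 make the side-chain fragment.

Step 2. The enamine addition may stall at the hindered C5, next to the ketal carbon, or show poor facial selectivity. The fallback sets out from 2 and comes back at 4. S-Ethyl propanethioate is silylated (LiN(i-Pr)2, Me3SiCl, THF, −78 °C) to (Z)-1-(ethylsulfanyl)-1-(trimethylsilyloxy)prop-1-ene F1. Mukaiyama–Michael addition of this ketene thioacetal to 2 with Cu(OTf)2 and tert-butyl-bis(oxazoline) of the handedness that delivers the drawn C5 configuration (chelation of the β-keto ester, CH2Cl2, −78 °C) would give the S-ethyl thioester analogue of 4 F2. Fukuyama reduction (Et3SiH, Pd/C, acetone) would convert it into aldehyde 4.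

Step 3. The ring closure may show poor facial selectivity at C4 (methyl instead of formyl taking the axial site), besides some O-alkylation of the β-keto ester. The fallback sets out from 2 and comes back at 8, and sets C4 after ring A exists. Acetaldehyde is added to 2 under the conditions of step 2 to give methyl (6S)-5,5-dimethoxy-2-oxo-6-(2-oxoethyl)cyclohex-3-ene-1-carboxylate F3. The same two-stage annulation with 5 would give, through the chloropropyl keto ester F4, the bicyclic 4-formyl keto ester F5, whose C4 is tertiary and needs no control. NH3/I2 would give the 4-cyano keto ester F6. Deprotonation (LiN(i-Pr)2, THF, −78 °C) and MeI should methylate the exocyclic nitrile anion from the equatorial α side, anti to the axial C10 ester, to give 8.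

Step 22. The catalyst may be inhibited, the epoxide may be opened by the neighbouring C16 hydroxyl during the slow photochemical reaction, or the spiro enol ether may be opened by acid on isolation. The fallback sets out from 36 and comes back at 37. Anti-Markovnikov hydration of the terminal alkyne ([CpRu(MeCN)3]PF6, 5,5'-bis(trifluoromethyl)-2,2'-bipyridine, acetone–H2O, rt) would give an aldehyde that closes with the C16 hydroxyl to the 15-hydroxy-15,16-epoxy lactol F7. Mesylation and elimination (MsCl, Et3N, CH2Cl2, −20 °C to rt) would then give 37.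

Further compounds
F1 | step 2 | (Z)-1-(ethylsulfanyl)-1-(trimethylsilyloxy)prop-1-ene | C/C=C(/O[Si](C)(C)C)SCC
F2 | step 2 | S-ethyl thioester analogue of 4 (same configuration at the ring carbon bearing the side chain) | COC1(OC)C=CC(=O)C(C(=O)OC)[C@@H]1C(C)C(=O)SCC
F3 | step 3 | methyl (6S)-5,5-dimethoxy-2-oxo-6-(2-oxoethyl)cyclohex-3-ene-1-carboxylate | COC1(OC)C=CC(=O)C(C(=O)OC)[C@@H]1CC=O
F4 | step 3 | methyl 1-(3-chloropropyl)-5,5-dimethoxy-2-oxo-6-(2-oxoethyl)cyclohex-3-ene-1-carboxylate (chloropropyl trans to the side chain) | COC1(OC)C=CC(=O)[C@](CCCCl)(C(=O)OC)[C@@H]1CC=O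
F5 | step 3 | methyl 4-formyl-6,6-dimethoxy-9-oxo-trans-decal-7-ene-10β-carboxylate (C4 epimers) | COC1(OC)C=CC(=O)[C@@]2(C(=O)OC)CCCC(C=O)[C@H]12
F6 | step 3 | methyl 4-cyano-6,6-dimethoxy-9-oxo-trans-decal-7-ene-10β-carboxylate (C4 epimers) | COC1(OC)C=CC(=O)[C@@]2(C(=O)OC)CCCC(C#N)[C@H]12
F7 | step 22 | 6β-acetoxy-15-hydroxy-8β,17;9α,13;15,16-triepoxylabdan-19,20-olide (lactol) | CC(=O)O[C@@H]1C[C@@]2(CO2)[C@]2(CC[C@]3(CC(O)OC3)O2)[C@]23CCC[C@](C)(C(=O)OC2)[C@H]13
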